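**Retrosynthetic overview**

1. Feature used: ring A (C4a, C5, C6, C7, C8, C8a) is a fully substituted benzene fused to ring B along C4a–C8a, with oxygen at C6, C7 and C8. A 1,7-diyne (C5≡C4a and C8a≡C8, tethered through C4=C3–C2–C1) plus a C6≡C7 alkyne maps onto both rings.
2. Key disconnection: CpCo(CO)2 [2+2+2] cocyclisation of a siloxy-enediyne with bis(pinacolboryl)acetylene forms C4a–C8a, C5–C6 and C7–C8 and closes rings B and A together (ring A built de novo). C–B to C–O oxidation, desilylation and phenol methylation finish.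
3. Enediyne: the C3=C4 bond needs the ethynyl group cis to C2, which is the E descriptor because CH2OSi outranks C2. It comes from a Horner–Wadsworth–Emmons reaction of an α-phosphono γ-lactone with 3-(trimethylsilyl)propynal. The C8 siloxyalkyne comes from the C8a terminal alkyne by acetylide oxidation and O-silylation.
4. Stereocentres: C2 by Evans alkylation with tert-butyl bromoacetate; C1 by rhodium-catalysed enantioselective conjugate alkynylation of the arylidene Meldrum's acid of veratraldehyde.
5. Ring order: a temporary γ-lactone (opened again by reduction), then rings B and A in the key step.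

Key step: step 15

Remark on locants: the target locants C1–C8a are used for the corresponding carbons of all intermediates; C2a and C3a are the CH2O carbons on C2 and C3.
Assumption: the (S)-bisphosphine in step 2 delivers the (R)-adduct 5; if the sense of induction is the opposite, the enantiomeric ligand is used.

**Route**

Step 1
Reactants: 1 3,4-dimethoxybenzaldehyde; 2 Meldrum's acid
Product: 3 5-(3,4-dimethoxybenzylidene) Meldrum's acid
Conditions: H2O, 75 °C
Reagents that add atoms: none
Why: Knoevenagel condensation, in which the very acidic methylene of 2 condenses with the aryl aldehyde without added base and the alkylidene product precipitates from water.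

Step 2
Reactants: 3 arylidene Meldrum's acid; 4 trimethylsilylacetylene
Product: 5 (R)-alkynyl adduct of Meldrum's acid
Conditions: [Rh(OAc)(C2H4)2]2 (2.5 mol %, monovalent rhodium), (S)-3,5-xylyl-MeO-BIPHEP (5.5 mol %), 4 (3 equiv), 1,4-dioxane, 15 °C
Reagents that add atoms: none
Why: Rhodium-catalysed enantioselective conjugate alkynylation, in which an alkynylrhodium species formed from 4 adds to the electrophilic β-carbon of 3, the chiral bisphosphine selects the face and sets C1 as R, and the silyl group holds back alkyne dimerisation.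

Step 3
Reactants: 5 alkynyl adduct
Product: 7 (3R)-3-(3,4-dimethoxyphenyl)-5-(trimethylsilyl)pent-4-ynoic acid, via malonic acid 6 (not isolated)
Conditions: DMF/H2O (10:1), 100 °C
Reagents that add atoms: water, O
Why: Hydrolysis of the cyclic acylal to malonic acid 6 followed by thermal decarboxylation, a neutral unmasking that should leave the C–Si bond and the non-enolisable C1 centre untouched.

Step 4
Reactants: 7 pentynoic acid; 8 (4R)-4-benzyl-1,3-oxazolidin-2-one
Product: 10 N-acyl oxazolidinone, via mixed pivalic anhydride 9 (not isolated)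
Conditions: t-BuCOCl, Et3N, THF, −20 °C; then LiCl, 8, −20 °C to rt
Reagents that add atoms: none
Why: N-acylation of the oxazolidinone through the mixed pivalic anhydride (LiCl/Et3N variant), which attaches the chiral auxiliary without strong base and without touching C1.

Step 5
Reactants: 10 N-acyl oxazolidinone; 11 tert-butyl bromoacetate
Product: 13 C2-alkylated imide (3R,4R), via sodium Z-enolate 12 (not isolated)
Conditions: NaN(SiMe3)2 (1.1 equiv), THF, −78 °C; 11, −78 to −40 °C
Reagents that add atoms: none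
Why: Evans asymmetric alkylation, in which the chelated sodium Z-enolate is alkylated on the face opposite the benzyl group of the (R)-auxiliary, setting C2 as R by reagent control that should override the neighbouring C1 centre.

Step 6
Reactants: 13 alkylated imide
Product: 15 (4R)-4-[(1R)-1-aryl-3-(trimethylsilyl)prop-2-yn-1-yl]oxolan-2-one, via hydroxy ester 14 (not isolated)
Conditions: LiBH4, MeOH (1 equiv), THF, 0 °C; then p-TsOH·H2O (cat.), toluene, 80 °C
Reagents that add atoms: none
Why: Reductive cleavage of the imide with LiBH4 (tert-butyl ester untouched) frees the C2a hydroxyl and the auxiliary, and acid-catalysed lactonisation of 14 with loss of isobutene should give the γ-lactone without affecting C1 or C2.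

Step 7
Reactants: 15 γ-lactone
Product: 18 α-(diethoxyphosphoryl) lactone (C3 epimers), via lithium enolate 16 (not isolated), via phosphonite 17 (not isolated)
Conditions: LiN(iPr)2 (1.1 equiv), THF, −78 °C; ClP(OEt)2, −78 °C to rt; then 30 % H2O2, 0 °C
Reagents that add atoms: diethyl chlorophosphite, CCOP(Cl)OCC; hydrogen peroxide, OO
Why: Enolate C-phosphinylation then oxidation, in which the lithium enolate reacts at carbon with the soft trivalent phosphorus chloride and H2O2 oxidises the phosphonite to the phosphonate; the new C3 centre is of no consequence because it becomes trigonal in step 9.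

Step 8
Reactants: 18 phosphono lactone
Product: 19 phosphono lactone with free C8a alkyne
Conditions: K2CO3, MeOH, rt; acidic work-up
Reagents that add atoms: none
Why: Base-catalysed methanolysis of the C(sp)–Si bond (protiodesilylation), done before the second silyl-capped alkyne is brought in so that the two alkynes stay distinguishable.

Step 9
Reactants: 19 phosphono lactone; 20 3-(trimethylsilyl)prop-2-ynal
Product: 22 (E)-alkylidene lactone, via sodium phosphonate carbanion 21 (not isolated)
Conditions: NaH (1.05 equiv), THF, 0 °C; 20, 0 °C to rt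
Reagents that add atoms: none
Why: Horner–Wadsworth–Emmons olefination, in which NaH deprotonates only the acidic phosphonate C–H beside the terminal alkyne and the stabilised carbanion should give mainly the alkylidene lactone with the alkynyl group trans to the carbonyl and so cis to C2 (E), any Z isomer being removed by chromatography.

Step 10
Reactants: 22 alkylidene lactone
Product: 23 enyne 1,4-diol
Conditions: iBu2AlH (4.5 equiv), CH2Cl2, −78 to −20 °C; aq. potassium sodium tartrate
Reagents that add atoms: none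
Why: 1,2-Reduction of the unsaturated lactone with iBu2AlH should give the 1,4-diol without touching the enyne, the terminal alkyne or the alkene geometry.

Step 11
Reactants: 23 diol
Product: 24 bis(tert-butyldimethylsilyl) ether
Conditions: TBSCl (2.5 equiv), imidazole, DMF, rt
Reagents that add atoms: tert-butyldimethylsilyl chloride, CC(C)(C)[Si](C)(C)Cl
Why: Imidazole-promoted silylation of both primary alcohols masks them for the strongly basic and organometallic steps that follow.

Step 12
Reactants: 24 bis-silyl ether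
Product: 27 C8 triisopropylsiloxy alkyne with C5–SiMe3, via lithium acetylide 25 (not isolated), via lithium ynolate 26 (not isolated)
Conditions: LiN(SiMe3)2 (1.1 equiv), THF, −78 °C; t-BuOOLi (from t-BuOOH and LiN(SiMe3)2), −78 to 0 °C; iPr3SiOTf, −78 °C
Reagents that add atoms: tert-butyl hydroperoxide, CC(C)(C)OO; triisopropylsilyl triflate, CC(C)[Si](OS(=O)(=O)C(F)(F)F)(C(C)C)C(C)C
Why: Oxidation of a lithium acetylide by lithium tert-butyl peroxide to the ynolate and O-silylation with a bulky silyl triflate, the known route from terminal alkynes to siloxyalkynes, which should act only at C8a because that is the only alkyne with an acidic hydrogen.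

Step 13
Reactants: 27 siloxyalkyne with C5–SiMe3
Product: 28 (E)-enediyne with terminal C5 alkyne and C8 siloxyalkyne
Conditions: K2CO3 (0.2 equiv), MeOH/THF (1:1), 0 °C, stopped at full conversion
Reagents that add atoms: none
Why: Protiodesilylation of the alkynyl C–SiMe3 bond with catalytic methoxide, relying on attack at the unhindered SiMe3 group being much faster than at the shielded silicon of the triisopropylsilyl ynol ether or of the tert-butyldimethylsilyl ethers.

Step 14
Reactants: 29 trichloroethylene; 30 2-isopropoxy-4,4,5,5-tetramethyl-1,3,2-dioxaborolane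
Product: 33 bis(pinacolboryl)acetylene, via dilithioacetylene 31 (not isolated), via bis-borate complex 32 (not isolated)
Conditions: n-BuLi (3 equiv), Et2O, −78 °C to rt; 30 (2 equiv), −78 °C; HCl·Et2O, −78 °C to rt
Reagents that add atoms: none
Why: Borylation of an acetylide, in which dilithioacetylene (from trichloroethylene by deprotonation, elimination and two chlorine–lithium exchanges) adds to two molecules of the borate ester and HCl removes isopropoxide from the bis-ate complex.

Step 15
Reactants: 28 (E)-enediyne; 33 bis(pinacolboryl)acetylene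
Product: 35 6,7-diboryl-8-siloxy-1-aryl-1,2-dihydronaphthalene bis(silyl ether), via cobaltacyclopentadiene 34 (not isolated)
Conditions: CpCo(CO)2 (20 mol %, monovalent cobalt), 33 (4 equiv), degassed toluene, 110 °C, hν (visible lamp), 28 added over 10 h
Reagents that add atoms: none
Why: CpCo(CO)2 loses CO under heat and light, binds both alkynes of 28 and couples them oxidatively to cobaltacyclopentadiene 34 (trivalent cobalt), which forms C4a–C8a and closes ring B as a six-membered ring through the tether C1–C2–C3=C4. Alkyne 33 then coordinates and inserts, and reductive elimination forms C5–C6 and C7–C8, closing ring A as the benzene ring and returning monovalent cobalt. The closest known reaction type is the cobalt-mediated [2+2+2] cocyclisation of α,ω-diynes with silyl- or boryl-substituted alkynes. No stereocentre is formed, and C1 and C2, both sp3 and outside the reacting π systems, should pass through unchanged. The step needs cross-selectivity over self-trimerisation of 28, secured by the excess of 33 (too hindered to trimerise itself) and slow addition of 28; the tether fixes the regiochemistry (OSi at C8, H at C5, boron at C6 and C7), and the E geometry of C3=C4, with the ethynyl group cis to C2, lets both alkynes reach the same cobalt.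

Step 16
Reactants: 35 diboryl arene
Product: 36 6,7-dihydroxy arene (catechol)
Conditions: NaBO3·4H2O (6 equiv), THF/H2O (1:1), rt, argon
Reagents that add atoms: sodium perborate, [Na+].[O-]OB=O
Why: Perborate oxidation of aryl–boron bonds (1,2-shift of aryl from boron to oxygen, then hydrolysis) should turn both boronic esters into phenols under mild conditions that leave the silyl ethers and the C3=C4 bond intact.

Step 17
Reactants: 36 catechol
Product: 37 pentaol (6,7,8-triol, 2a,3a-diol)
Conditions: Bu4NF (5 equiv), THF, 0 °C to rt, argon; aq. NH4Cl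
Reagents that add atoms: none
Why: Fluoride-induced cleavage of all three silicon–oxygen bonds (desilylation), run with exclusion of air because the 6,7,8-trihydroxyarene is easily oxidised.

Step 18
Reactants: 37 pentaol
Product: 38 CNP0274357.1
Conditions: MeI (6 equiv), K2CO3, acetone, 50 °C, argon
Reagents that add atoms: iodomethane, CI
Why: Williamson ether synthesis under phenol-selective conditions, in which K2CO3 deprotonates only the three phenols and not the two primary alcohols, so MeI should methylate O6, O7 and O8 alone and leave C1 and C2 unchanged.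

**Compound list**

1 | 3,4-dimethoxybenzaldehyde (veratraldehyde) | COc1ccc(C=O)cc1OC | starting material
2 | 2,2-dimethyl-1,3-dioxane-4,6-dione (Meldrum's acid) | CC1(C)OC(=O)CC(=O)O1 | starting material
3 | 5-(3,4-dimethoxybenzylidene)-2,2-dimethyl-1,3-dioxane-4,6-dione | COc1ccc(C=C2C(=O)OC(C)(C)OC2=O)cc1OC | intermediate
4 | ethynyltrimethylsilane (trimethylsilylacetylene) | C#C[Si](C)(C)C | starting material
5 | 5-[(1R)-1-(3,4-dimethoxyphenyl)-3-(trimethylsilyl)prop-2-yn-1-yl]-2,2-dimethyl-1,3-dioxane-4,6-dione | COc1ccc([C@H](C#C[Si](C)(C)C)C2C(=O)OC(C)(C)OC2=O)cc1OC | intermediate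
6 | 2-[(1R)-1-(3,4-dimethoxyphenyl)-3-(trimethylsilyl)prop-2-yn-1-yl]propanedioic acid | COc1ccc([C@H](C#C[Si](C)(C)C)C(C(=O)O)C(=O)O)cc1OC | intermediate
7 | (3R)-3-(3,4-dimethoxyphenyl)-5-(trimethylsilyl)pent-4-ynoic acid | COc1ccc([C@H](C#C[Si](C)(C)C)CC(=O)O)cc1OC | intermediate
8 | (4R)-4-benzyl-1,3-oxazolidin-2-one | O=C1N[C@H](Cc2ccccc2)CO1 | starting material
9 | mixed anhydride of 7 with pivalic acid | COc1ccc([C@H](C#C[Si](C)(C)C)CC(=O)OC(=O)C(C)(C)C)cc1OC | intermediate
10 | (4R)-4-benzyl-3-[(3R)-3-(3,4-dimethoxyphenyl)-5-(trimethylsilyl)pent-4-ynoyl]-1,3-oxazolidin-2-one | COc1ccc([C@H](C#C[Si](C)(C)C)CC(=O)N2[C@H](Cc3ccccc3)COC2=O)cc1OC | intermediate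
11 | tert-butyl bromoacetate | CC(C)(C)OC(=O)CBr | starting material
12 | sodium (Z)-enolate of 10 | [Na+].COc1ccc([C@H](C#C[Si](C)(C)C)/C=C(\[O-])N2[C@H](Cc3ccccc3)COC2=O)cc1OC | intermediate
13 | tert-butyl (3R,4R)-3-{[(4R)-4-benzyl-2-oxo-1,3-oxazolidin-3-yl]carbonyl}-4-(3,4-dimethoxyphenyl)-6-(trimethylsilyl)hex-5-ynoate | COc1ccc([C@H](C#C[Si](C)(C)C)[C@@H](CC(=O)OC(C)(C)C)C(=O)N2[C@H](Cc3ccccc3)COC2=O)cc1OC | intermediate
14 | tert-butyl (3R,4R)-4-(3,4-dimethoxyphenyl)-3-(hydroxymethyl)-6-(trimethylsilyl)hex-5-ynoate | COc1ccc([C@H](C#C[Si](C)(C)C)[C@@H](CC(=O)OC(C)(C)C)CO)cc1OC | intermediate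
15 | (4R)-4-[(1R)-1-(3,4-dimethoxyphenyl)-3-(trimethylsilyl)prop-2-yn-1-yl]oxolan-2-one | COc1ccc([C@H](C#C[Si](C)(C)C)[C@H]2CC(=O)OC2)cc1OC | intermediate
16 | lithium enolate of 15 | [Li+].COc1ccc([C@H](C#C[Si](C)(C)C)[C@H]2C=C([O-])OC2)cc1OC | intermediate
17 | diethyl {(4R)-4-[(1R)-1-(3,4-dimethoxyphenyl)-3-(trimethylsilyl)prop-2-yn-1-yl]-2-oxooxolan-3-yl}phosphonite (C3 epimers) | COc1ccc([C@H](C#C[Si](C)(C)C)[C@H]2C(P(OCC)OCC)C(=O)OC2)cc1OC | intermediate
18 | diethyl {(4R)-4-[(1R)-1-(3,4-dimethoxyphenyl)-3-(trimethylsilyl)prop-2-yn-1-yl]-2-oxooxolan-3-yl}phosphonate (C3 epimers) | COc1ccc([C@H](C#C[Si](C)(C)C)[C@H]2C(P(=O)(OCC)OCC)C(=O)OC2)cc1OC | intermediate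
19 | diethyl {(4R)-4-[(1S)-1-(3,4-dimethoxyphenyl)prop-2-yn-1-yl]-2-oxooxolan-3-yl}phosphonate (C3 epimers) | COc1ccc([C@H](C#C)[C@H]2C(P(=O)(OCC)OCC)C(=O)OC2)cc1OC | intermediate
20 | 3-(trimethylsilyl)prop-2-ynal | C[Si](C)(C)C#CC=O | starting material
21 | sodium salt of the phosphonate carbanion of 19 | [Na+].COc1ccc([C@H](C#C)[C@H]2[C-](P(=O)(OCC)OCC)C(=O)OC2)cc1OC | intermediate
22 | (3E,4S)-4-[(1S)-1-(3,4-dimethoxyphenyl)prop-2-yn-1-yl]-3-[3-(trimethylsilyl)prop-2-yn-1-ylidene]oxolan-2-one | COc1ccc([C@H](C#C)[C@@H]2COC(=O)/C2=C/C#C[Si](C)(C)C)cc1OC | intermediate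
23 | (2E,3S)-3-[(1S)-1-(3,4-dimethoxyphenyl)prop-2-yn-1-yl]-2-[3-(trimethylsilyl)prop-2-yn-1-ylidene]butane-1,4-diol | COc1ccc([C@H](C#C)[C@H](CO)/C(CO)=C\C#C[Si](C)(C)C)cc1OC | intermediate
24 | (2S,3E)-1-[(tert-butyldimethylsilyl)oxy]-3-{[(tert-butyldimethylsilyl)oxy]methyl}-2-[(1S)-1-(3,4-dimethoxyphenyl)prop-2-yn-1-yl]-6-(trimethylsilyl)hex-3-en-5-yne | COc1ccc([C@H](C#C)[C@H](CO[Si](C)(C)C(C)(C)C)/C(CO[Si](C)(C)C(C)(C)C)=C\C#C[Si](C)(C)C)cc1OC | intermediate
25 | lithium acetylide of 24 (at C8) | [Li+].COc1ccc([C@H](C#[C-])[C@H](CO[Si](C)(C)C(C)(C)C)/C(CO[Si](C)(C)C(C)(C)C)=C\C#C[Si](C)(C)C)cc1OC | intermediate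
26 | lithium ynolate (C8–O−) derived from 25 | [Li+].COc1ccc([C@H](C#C[O-])[C@H](CO[Si](C)(C)C(C)(C)C)/C(CO[Si](C)(C)C(C)(C)C)=C\C#C[Si](C)(C)C)cc1OC | intermediate
27 | (2S,3E)-1-[(tert-butyldimethylsilyl)oxy]-3-{[(tert-butyldimethylsilyl)oxy]methyl}-2-{(1R)-1-(3,4-dimethoxyphenyl)-3-[(triisopropylsilyl)oxy]prop-2-yn-1-yl}-6-(trimethylsilyl)hex-3-en-5-yne | COc1ccc([C@H](C#CO[Si](C(C)C)(C(C)C)C(C)C)[C@H](CO[Si](C)(C)C(C)(C)C)/C(CO[Si](C)(C)C(C)(C)C)=C\C#C[Si](C)(C)C)cc1OC | intermediate
28 | (2S,3E)-1-[(tert-butyldimethylsilyl)oxy]-3-{[(tert-butyldimethylsilyl)oxy]methyl}-2-{(1R)-1-(3,4-dimethoxyphenyl)-3-[(triisopropylsilyl)oxy]prop-2-yn-1-yl}hex-3-en-5-yne (ethynyl cis to C2) | COc1ccc([C@H](C#CO[Si](C(C)C)(C(C)C)C(C)C)[C@H](CO[Si](C)(C)C(C)(C)C)/C(CO[Si](C)(C)C(C)(C)C)=C\C#C)cc1OC | intermediate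
29 | trichloroethylene | ClC=C(Cl)Cl | starting material
30 | 2-isopropoxy-4,4,5,5-tetramethyl-1,3,2-dioxaborolane | CC(C)OB1OC(C)(C)C(C)(C)O1 | starting material
31 | dilithioacetylene | [Li]C#C[Li] | intermediate
32 | dilithium ethyne-1,2-diylbis(isopropoxy pinacol borate) | [Li+].[Li+].CC(C)O[B-]1(OC(C)(C)C(C)(C)O1)C#C[B-]1(OC(C)C)OC(C)(C)C(C)(C)O1 | intermediate
33 | 1,2-bis(4,4,5,5-tetramethyl-1,3,2-dioxaborolan-2-yl)ethyne | CC1(C)OB(C#CB2OC(C)(C)C(C)(C)O2)OC1(C)C | intermediate
34 | cyclopentadienylcobalt cobaltacyclopentadiene (Co bonded to C5 and C8, ring B closed) | COc1ccc([C@@H]2C3=C(O[Si](C(C)C)(C(C)C)C(C)C)[Co](C4C=CC=C4)C=C3C=C(CO[Si](C)(C)C(C)(C)C)[C@H]2CO[Si](C)(C)C(C)(C)C)cc1OC | intermediate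
35 | (1R,2S)-2,3-bis{[(tert-butyldimethylsilyl)oxy]methyl}-1-(3,4-dimethoxyphenyl)-6,7-bis(4,4,5,5-tetramethyl-1,3,2-dioxaborolan-2-yl)-8-[(triisopropylsilyl)oxy]-1,2-dihydronaphthalene | COc1ccc([C@@H]2c3c(cc(B4OC(C)(C)C(C)(C)O4)c(B4OC(C)(C)C(C)(C)O4)c3O[Si](C(C)C)(C(C)C)C(C)C)C=C(CO[Si](C)(C)C(C)(C)C)[C@H]2CO[Si](C)(C)C(C)(C)C)cc1OC | intermediate
36 | (1R,2S)-2,3-bis{[(tert-butyldimethylsilyl)oxy]methyl}-1-(3,4-dimethoxyphenyl)-8-[(triisopropylsilyl)oxy]-1,2-dihydronaphthalene-6,7-diol (target numbering) | COc1ccc([C@@H]2c3c(cc(O)c(O)c3O[Si](C(C)C)(C(C)C)C(C)C)C=C(CO[Si](C)(C)C(C)(C)C)[C@H]2CO[Si](C)(C)C(C)(C)C)cc1OC | intermediate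
37 | (1R,2S)-1-(3,4-dimethoxyphenyl)-2,3-bis(hydroxymethyl)-1,2-dihydronaphthalene-6,7,8-triol (target numbering) | COc1ccc([C@@H]2c3c(cc(O)c(O)c3O)C=C(CO)[C@H]2CO)cc1OC | intermediate
38 | [(1R,2S)-1-(3,4-dimethoxyphenyl)-6,7,8-trimethoxy-1,2-dihydronaphthalene-2,3-diyl]dimethanol (CNP0274357.1; aryl and C2 hydroxymethyl trans) | COc1ccc([C@@H]2c3c(cc(OC)c(OC)c3OC)C=C(CO)[C@H]2CO)cc1OC | target

**Step count**

Total steps: 18. Longest linear sequence: 17 (steps 1–13 and 15–18); step 14 is a one-step branch.

**Steps most likely to fail**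

Step 15 (key cocyclisation). What may go wrong: self-oligomerisation of the diyne at cobalt, slow insertion of the hindered diboryl alkyne, and thermal 1,3-shift of silicon in the ynol ether before it is consumed. Fallback: separate the two stages with stoichiometric cobalt. The fallback sets out from 28, which is treated with CpCo(PPh3)2 (1 equiv, monovalent cobalt) in toluene at rt; this should give the isolable triphenylphosphine cobaltacyclopentadiene F1, so the ynol ether is consumed without heating. F1 is then heated with excess 33 and added PPh3 in toluene at 110 °C, which should release arene 35, where the route is rejoined.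

Step 13 (C–SiMe3 cleavage beside the ynol silyl ether). What may go wrong: methanolysis of the O–Si bond of the ynol ether competing with C–Si cleavage, with loss of the protecting group and collapse of the ynol to an ester. Fallback: bring in C5 without silicon and free the alkyne with a bulky amide base. The fallback sets out from 19, which undergoes the same Horner–Wadsworth–Emmons reaction (NaH, THF) with 2-bromoprop-2-enal (from acrolein, Br2, then Et3N) to give bromodiene lactone F2. iBu2AlH reduction gives bromodiene diol F3, and TBSCl/imidazole gives bis-silyl ether F4. Acetylide oxidation and O-silylation as in step 12, kept at or below −20 °C, gives bromodiene siloxyalkyne F5. Dehydrobromination with LiN(iPr)2 (2.2 equiv, THF, −78 °C, then aq. NH4Cl) should give 28, where the route is rejoined.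

Step 2 (enantioselective alkynylation). What may go wrong: poor facial selectivity with the electron-rich arylidene, or alkyne dimerisation at rhodium. Fallback: racemic addition and resolution through the auxiliary already in the route. The fallback sets out from 3, to which BrMgC≡CSiMe3 (from 4 and EtMgBr, THF, 0 °C) adds to give racemic adduct F6. DMF/H2O at 100 °C gives racemic acid F7. Coupling with 8 as in step 4 gives 10 together with its C1 epimer F8; the two diastereomers are separated by chromatography or crystallisation, and the route is rejoined at 10.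

**Further compounds**

F1 | step 15 | cyclopentadienyl(triphenylphosphine)cobalt cobaltacyclopentadiene from 28 | COc1ccc([C@@H]2C3=C(O[Si](C(C)C)(C(C)C)C(C)C)[Co](C4C=CC=C4)(P(c4ccccc4)(c4ccccc4)c4ccccc4)C=C3C=C(CO[Si](C)(C)C(C)(C)C)[C@H]2CO[Si](C)(C)C(C)(C)C)cc1OC
F2 | step 13 | (3E,4S)-3-(2-bromoprop-2-en-1-ylidene)-4-[(1S)-1-(3,4-dimethoxyphenyl)prop-2-yn-1-yl]oxolan-2-one | COc1ccc([C@H](C#C)[C@@H]2COC(=O)/C2=C/C(Br)=C)cc1OC
F3 | step 13 | (2E,3S)-2-(2-bromoprop-2-en-1-ylidene)-3-[(1S)-1-(3,4-dimethoxyphenyl)prop-2-yn-1-yl]butane-1,4-diol | COc1ccc([C@H](C#C)[C@H](CO)/C(CO)=C\C(Br)=C)cc1OC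
F4 | step 13 | bis(tert-butyldimethylsilyl) ether of F3 | COc1ccc([C@H](C#C)[C@H](CO[Si](C)(C)C(C)(C)C)/C(CO[Si](C)(C)C(C)(C)C)=C\C(Br)=C)cc1OC
F5 | step 13 | C8 triisopropylsiloxy alkyne derived from F4 | COc1ccc([C@H](C#CO[Si](C(C)C)(C(C)C)C(C)C)[C@H](CO[Si](C)(C)C(C)(C)C)/C(CO[Si](C)(C)C(C)(C)C)=C\C(Br)=C)cc1OC
F6 | step 2 | racemic 5-[1-(3,4-dimethoxyphenyl)-3-(trimethylsilyl)prop-2-yn-1-yl]-2,2-dimethyl-1,3-dioxane-4,6-dione | COc1ccc(C(C#C[Si](C)(C)C)C2C(=O)OC(C)(C)OC2=O)cc1OC
F7 | step 2 | racemic 3-(3,4-dimethoxyphenyl)-5-(trimethylsilyl)pent-4-ynoic acid | COc1ccc(C(C#C[Si](C)(C)C)CC(=O)O)cc1OC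
F8 | step 2 | (4R)-4-benzyl-3-[(3S)-3-(3,4-dimethoxyphenyl)-5-(trimethylsilyl)pent-4-ynoyl]-1,3-oxazolidin-2-one | COc1ccc([C@@H](C#C[Si](C)(C)C)CC(=O)N2[C@H](Cc3ccccc3)COC2=O)cc1OC
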